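**Abbreviations and assumption (one line each)**
Ar = 5-bromo-2-methoxy-4,6-bis(methoxymethoxy)-3-(3-methylbut-2-en-1-yl)phenyl; R* = (2R)-5-methyl-2-(prop-1-en-2-yl)hex-5-en-1-yl.
Assumption: the side-chain stereocentre is (R), as read from the SMILES; carbinol 33 is carried as a mixture of epimers at the carbinol carbon, which step 18 erases.

**Retrosynthetic overview**
1. Target ⇐ aryl–C(=O) bond made last: aryllithium from bromide 29 plus 3-(TBSO)benzaldehyde, then oxidation and removal of TBS and two MOM groups.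
2. Both C(CH3)=CH2 units ⇐ methyl ketones (Wittig); these come from a δ-keto N-acyl oxazolidinone.
3. Key C–C bond: Cα–CH2CH2COCH3, formed by auxiliary-controlled Michael addition of the titanium enolate of imide 18 to methyl vinyl ketone; this sets the (R) centre.
4. Imide 18 ⇐ hexasubstituted benzaldehyde 10 (Meldrum's acid homologation); 10 ⇐ 2,4,6-trihydroxybenzaldehyde by MOM protection, O-allylation/Claisen, O-methylation, bromination and cross-metathesis.
5. No ring is constructed: both benzene rings are bought; the oxazolidinone is a recovered auxiliary.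

**Route**

Step 1
Reactants: 1 2,4,6-trihydroxybenzaldehyde
Product: 2 2-hydroxy-4,6-bis(methoxymethoxy)benzaldehyde
Conditions: MOMCl (2.2 equiv), i-Pr2NEt, CH2Cl2, 0 °C to rt
Reagents that add atoms: chloromethyl methyl ether (MOMCl), COCCl
Why: O-alkylation (MOM protection) stops at the bis-ether because the last ortho-OH is hydrogen-bonded to the aldehyde and is the least nucleophilic.

Step 2
Reactants: 2 2-hydroxy-4,6-bis(methoxymethoxy)benzaldehyde; 3 allyl bromide
Product: 4 2,4-bis(methoxymethoxy)-6-(prop-2-en-1-yloxy)benzaldehyde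
Conditions: K2CO3, DMF, 60 °C
Reagents that add atoms: none
Why: Williamson ether synthesis on the single remaining phenol under forcing carbonate conditions.

Step 3
Reactants: 4 2,4-bis(methoxymethoxy)-6-(prop-2-en-1-yloxy)benzaldehyde
Product: 6 2-hydroxy-4,6-bis(methoxymethoxy)-3-(prop-2-en-1-yl)benzaldehyde, via ortho-dienone 5 (not isolated)
Conditions: PhNEt2, 190 °C, sealed tube
Reagents that add atoms: none
Why: Aromatic Claisen rearrangement can deliver the allyl group only to the one free ortho carbon of the allyl ether, and tautomerisation restores the chelated phenol.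

Step 4
Reactants: 6 2-hydroxy-4,6-bis(methoxymethoxy)-3-(prop-2-en-1-yl)benzaldehyde
Product: 7 2-methoxy-4,6-bis(methoxymethoxy)-3-(prop-2-en-1-yl)benzaldehyde
Conditions: MeI, K2CO3, DMF, 40 °C
Reagents that add atoms: iodomethane, CI
Why: Williamson O-methylation of the only free phenol fixes the methoxy group between the allyl-bearing and formyl-bearing carbons.

Step 5
Reactants: 7 2-methoxy-4,6-bis(methoxymethoxy)-3-(prop-2-en-1-yl)benzaldehyde
Product: 8 5-bromo-2-methoxy-4,6-bis(methoxymethoxy)-3-(prop-2-en-1-yl)benzaldehyde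
Conditions: NBS, MeCN, 0 °C
Reagents that add atoms: N-bromosuccinimide, O=C1CCC(=O)N1Br
Why: Electrophilic aromatic bromination takes the single remaining ring C–H, activated by two ortho and one para oxygen, faster than the monosubstituted alkene reacts.

Step 6
Reactants: 8 5-bromo-2-methoxy-4,6-bis(methoxymethoxy)-3-(prop-2-en-1-yl)benzaldehyde; 9 2-methylbut-2-ene
Product: 10 5-bromo-2-methoxy-4,6-bis(methoxymethoxy)-3-(3-methylbut-2-en-1-yl)benzaldehyde (ArCHO)
Conditions: Grubbs II (3 mol%), 2-methylbut-2-ene/CH2Cl2, 40 °C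
Reagents that add atoms: none
Why: Olefin cross-metathesis of a terminal allyl arene with excess 2-methylbut-2-ene gives the prenyl group and releases propene.

Step 7
Reactants: 10 ArCHO; 11 Meldrum's acid
Product: 13 5-(Ar-methyl)-2,2-dimethyl-1,3-dioxane-4,6-dione, via arylidene Meldrum's acid 12 (not isolated)
Conditions: L-proline (20 mol%), Hantzsch ester (1.1 equiv), EtOH, rt
Reagents that add atoms: none
Why: Knoevenagel condensation followed by in situ conjugate transfer hydrogenation reduces only the doubly activated C=C, leaving the prenyl alkene and the aryl bromide untouched.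

Step 8
Reactants: 13 5-(Ar-methyl)-2,2-dimethyl-1,3-dioxane-4,6-dione
Product: 15 3-Ar-propanoic acid, via substituted malonic acid 14 (not isolated)
Conditions: pyridine/H2O (10:1), 100 °C
Reagents that add atoms: water, O
Why: Hydrolytic opening of the Meldrum's acid ring and thermal decarboxylation of the malonic acid proceed under near-neutral conditions that the MOM ethers tolerate.

Step 9
Reactants: 15 3-Ar-propanoic acid; 16 (R)-4-benzyl-1,3-oxazolidin-2-one
Product: 18 (4R)-4-benzyl-3-(3-Ar-propanoyl)-1,3-oxazolidin-2-one, via mixed pivalic anhydride 17 (not isolated)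
Conditions: PivCl, Et3N, THF, −20 °C; then 16, LiCl, rt
Reagents that add atoms: none
Why: N-acylation through the mixed anhydride occurs at the unhindered carbonyl and avoids butyllithium, which would attack the aryl bromide.

Step 10
Reactants: 18 (4R)-4-benzyl-3-(3-Ar-propanoyl)-1,3-oxazolidin-2-one; 19 methyl vinyl ketone
Product: 21 (4R)-4-benzyl-3-[(2R)-2-(Ar-methyl)-5-oxohexanoyl]-1,3-oxazolidin-2-one, via titanium (Z)-enolate 20 (not isolated)
Conditions: TiCl3(Oi-Pr) [TiCl4/Ti(Oi-Pr)4 3:1], i-Pr2NEt, CH2Cl2, 0 °C, 1 h; then MVK, 0 °C; aq NH4Cl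
Reagents that add atoms: none
Why: Auxiliary-controlled Michael addition in which the chelated (Z)-enolate is shielded on one face by the benzyl group of the (R)-oxazolidinone, so the enone adds to the opposite face (same sense as Evans alkylation) and sets the new centre as (2R).

Step 11
Reactants: 21 (4R)-4-benzyl-3-[(2R)-2-(Ar-methyl)-5-oxohexanoyl]-1,3-oxazolidin-2-one
Product: 23 (2R)-2-(Ar-methyl)-5-oxohexanoic acid, via peroxy acid 22 (not isolated)
Conditions: LiOH, 30% H2O2, THF/H2O, 0 °C; then aq Na2SO3; cold 1 M HCl to pH 3–4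
Reagents that add atoms: hydrogen peroxide, OO
Why: Hydroperoxide attacks the exocyclic imide carbonyl selectively (nucleophilic acyl substitution), sulfite reduces the peracid, and the weakly basic conditions do not epimerise the α-centre.

Step 12
Reactants: 23 (2R)-2-(Ar-methyl)-5-oxohexanoic acid
Product: 25 (2R)-2-(Ar-methyl)-N-methoxy-N-methyl-5-oxohexanamide, via acyl imidazole 24 (not isolated)
Conditions: CDI, CH2Cl2, rt, 1 h; then MeNH(OMe)·HCl, rt
Reagents that add atoms: N,O-dimethylhydroxylamine hydrochloride, CNOC.Cl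
Why: Amide coupling through the acyl imidazolide gives the Weinreb amide under mild conditions.

Step 13
Reactants: 25 (2R)-2-(Ar-methyl)-N-methoxy-N-methyl-5-oxohexanamide
Product: 26 (2R)-2-(Ar-methyl)-N-methoxy-N,5-dimethylhex-5-enamide
Conditions: Ph3PCH3Br, KHMDS, THF, 0 °C; then 25, 0 °C to rt
Reagents that add atoms: methyltriphenylphosphonium bromide, C[P+](c1ccccc1)(c1ccccc1)c1ccccc1.[Br-]
Why: Wittig methylenation takes the unhindered methyl ketone far faster than the Weinreb amide and does not touch the amide α-centre.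

Step 14
Reactants: 26 (2R)-2-(Ar-methyl)-N-methoxy-N,5-dimethylhex-5-enamide
Product: 28 (3R)-3-(Ar-methyl)-6-methylhept-6-en-2-one, via magnesium hemiaminal chelate 27 (not isolated)
Conditions: MeMgBr, THF, 0 °C; aq NH4Cl
Reagents that add atoms: methylmagnesium bromide, C[Mg]Br
Why: Weinreb ketone synthesis, in which the stable chelate prevents over-addition and releases the epimerisable ketone only on quench.

Step 15
Reactants: 28 (3R)-3-(Ar-methyl)-6-methylhept-6-en-2-one
Product: 29 (3R)-3-(Ar-methyl)-2,6-dimethylhepta-1,6-diene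
Conditions: Ph3PCH3Br (1.6 equiv), KHMDS (1.5 equiv), THF, 0 °C; then 28, −78 to 0 °C
Reagents that add atoms: methyltriphenylphosphonium bromide, C[P+](c1ccccc1)(c1ccccc1)c1ccccc1.[Br-]
Why: Wittig methylenation with base-free preformed ylide at low temperature builds the isopropenyl group, and any enolisation occurs mainly on the methyl side, so the (R) centre is kept.

Step 16
Reactants: 30 3-hydroxybenzaldehyde
Product: 31 3-(tert-butyldimethylsilyloxy)benzaldehyde
Conditions: TBSCl, imidazole, DMF, rt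
Reagents that add atoms: tert-butyldimethylsilyl chloride, CC(C)(C)[Si](C)(C)Cl
Why: Phenol silylation gives a protecting group that survives aryllithium addition and is later removed by fluoride.

Step 17
Reactants: 29 (3R)-3-(Ar-methyl)-2,6-dimethylhepta-1,6-diene; 31 3-(tert-butyldimethylsilyloxy)benzaldehyde
Product: 33 [3-(tert-butyldimethylsilyloxy)phenyl][4-methoxy-2,6-bis(methoxymethoxy)-3-(3-methylbut-2-en-1-yl)-5-R*-phenyl]methanol, via aryllithium 32 (not isolated)
Conditions: n-BuLi, THF, −78 °C, 20 min; then 31, −78 to −20 °C; aq NH4Cl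
Reagents that add atoms: none
Why: Bromine–lithium exchange at −78 °C outpaces any deprotonation, and the aryllithium, stabilised by two flanking OMOM groups, adds 1,2 to the aldehyde; the new carbinol centre forms unselectively and is removed in step 18.

Step 18
Reactants: 33 diaryl carbinol
Product: 34 [3-(tert-butyldimethylsilyloxy)phenyl][4-methoxy-2,6-bis(methoxymethoxy)-3-(3-methylbut-2-en-1-yl)-5-R*-phenyl]methanone
Conditions: Dess–Martin periodinane, NaHCO3, CH2Cl2, rt
Reagents that add atoms: none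
Why: Dess–Martin oxidation of the doubly benzylic alcohol is neutral and leaves the three alkenes and the acetals alone.

Step 19
Reactants: 34 silyl-protected benzophenone
Product: 35 (3-hydroxyphenyl)[4-methoxy-2,6-bis(methoxymethoxy)-3-(3-methylbut-2-en-1-yl)-5-R*-phenyl]methanone
Conditions: TBAF, THF, 0 °C; aq NH4Cl
Reagents that add atoms: none
Why: Fluoride-mediated desilylation cleaves the aryl silyl ether selectively.

Step 20
Reactants: 35 bis-MOM benzophenone
Product: 36 (3-hydroxyphenyl)[2,6-dihydroxy-4-methoxy-3-(3-methylbut-2-en-1-yl)-5-R*-phenyl]methanone (target)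
Conditions: HCl (0.5 M in MeOH), rt
Reagents that add atoms: none
Why: Acid-catalysed transacetalisation removes the two MOM groups ortho to the ketone under mild conditions, because each freed phenol is stabilised by a hydrogen bond to the carbonyl.

**Compound list**
1 | 2,4,6-trihydroxybenzaldehyde | O=Cc1c(O)cc(O)cc1O | starting material
2 | 2-hydroxy-4,6-bis(methoxymethoxy)benzaldehyde | O=Cc1c(O)cc(OCOC)cc1OCOC | intermediate
3 | allyl bromide | C=CCBr | starting material
4 | 2,4-bis(methoxymethoxy)-6-(prop-2-en-1-yloxy)benzaldehyde | C=CCOc1cc(OCOC)cc(OCOC)c1C=O | intermediate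
5 | 2,4-bis(methoxymethoxy)-6-oxo-5-(prop-2-en-1-yl)cyclohexa-1,3-diene-1-carbaldehyde (racemic ortho-dienone, not isolated) | C=CCC1C(OCOC)=CC(OCOC)=C(C=O)C1=O | intermediate
6 | 2-hydroxy-4,6-bis(methoxymethoxy)-3-(prop-2-en-1-yl)benzaldehyde | C=CCc1c(O)c(C=O)c(OCOC)cc1OCOC | intermediate
7 | 2-methoxy-4,6-bis(methoxymethoxy)-3-(prop-2-en-1-yl)benzaldehyde | C=CCc1c(OC)c(C=O)c(OCOC)cc1OCOC | intermediate
8 | 5-bromo-2-methoxy-4,6-bis(methoxymethoxy)-3-(prop-2-en-1-yl)benzaldehyde | C=CCc1c(OC)c(C=O)c(OCOC)c(Br)c1OCOC | intermediate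
9 | 2-methylbut-2-ene | CC=C(C)C | starting material
10 | 5-bromo-2-methoxy-4,6-bis(methoxymethoxy)-3-(3-methylbut-2-en-1-yl)benzaldehyde (ArCHO) | CC(C)=CCc1c(OC)c(C=O)c(OCOC)c(Br)c1OCOC | intermediate
11 | Meldrum's acid (2,2-dimethyl-1,3-dioxane-4,6-dione) | CC1(C)OC(=O)CC(=O)O1 | starting material
12 | 5-(Ar-methylidene)-2,2-dimethyl-1,3-dioxane-4,6-dione (not isolated) | CC1(C)OC(=O)C(=Cc2c(OC)c(CC=C(C)C)c(OCOC)c(Br)c2OCOC)C(=O)O1 | intermediate
13 | 5-(Ar-methyl)-2,2-dimethyl-1,3-dioxane-4,6-dione | CC1(C)OC(=O)C(Cc2c(OC)c(CC=C(C)C)c(OCOC)c(Br)c2OCOC)C(=O)O1 | intermediate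
14 | 2-(Ar-methyl)propanedioic acid (not isolated) | OC(=O)C(Cc1c(OC)c(CC=C(C)C)c(OCOC)c(Br)c1OCOC)C(=O)O | intermediate
15 | 3-Ar-propanoic acid | OC(=O)CCc1c(OC)c(CC=C(C)C)c(OCOC)c(Br)c1OCOC | intermediate
16 | (R)-4-benzyl-1,3-oxazolidin-2-one | O=C1N[C@H](Cc2ccccc2)CO1 | starting material
17 | 3-Ar-propanoic pivalic anhydride (not isolated) | CC(C)(C)C(=O)OC(=O)CCc1c(OC)c(CC=C(C)C)c(OCOC)c(Br)c1OCOC | intermediate
18 | (4R)-4-benzyl-3-(3-Ar-propanoyl)-1,3-oxazolidin-2-one | O=C(CCc1c(OC)c(CC=C(C)C)c(OCOC)c(Br)c1OCOC)N1[C@H](Cc2ccccc2)COC1=O | intermediate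
19 | methyl vinyl ketone (but-3-en-2-one) | C=CC(C)=O | starting material
20 | dichloro(isopropoxy)titanium (Z)-enolate of 18 (not isolated) | CC(C)O[Ti](Cl)(Cl)O/C(=C\Cc1c(OC)c(CC=C(C)C)c(OCOC)c(Br)c1OCOC)N1[C@H](Cc2ccccc2)COC1=O | intermediate
21 | (4R)-4-benzyl-3-[(2R)-2-(Ar-methyl)-5-oxohexanoyl]-1,3-oxazolidin-2-one | CC(=O)CC[C@H](Cc1c(OC)c(CC=C(C)C)c(OCOC)c(Br)c1OCOC)C(=O)N1[C@H](Cc2ccccc2)COC1=O | intermediate
22 | (2R)-2-(Ar-methyl)-5-oxohexaneperoxoic acid (not isolated) | CC(=O)CC[C@H](Cc1c(OC)c(CC=C(C)C)c(OCOC)c(Br)c1OCOC)C(=O)OO | intermediate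
23 | (2R)-2-(Ar-methyl)-5-oxohexanoic acid | CC(=O)CC[C@H](Cc1c(OC)c(CC=C(C)C)c(OCOC)c(Br)c1OCOC)C(=O)O | intermediate
24 | (2R)-2-(Ar-methyl)-1-(imidazol-1-yl)hexane-1,5-dione (not isolated) | CC(=O)CC[C@H](Cc1c(OC)c(CC=C(C)C)c(OCOC)c(Br)c1OCOC)C(=O)n1ccnc1 | intermediate
25 | (2R)-2-(Ar-methyl)-N-methoxy-N-methyl-5-oxohexanamide | CC(=O)CC[C@H](Cc1c(OC)c(CC=C(C)C)c(OCOC)c(Br)c1OCOC)C(=O)N(C)OC | intermediate
26 | (2R)-2-(Ar-methyl)-N-methoxy-N,5-dimethylhex-5-enamide | C=C(C)CC[C@H](Cc1c(OC)c(CC=C(C)C)c(OCOC)c(Br)c1OCOC)C(=O)N(C)OC | intermediate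
27 | bromomagnesium (3R)-3-(Ar-methyl)-2-[methoxy(methyl)amino]-6-methylhept-6-en-2-olate (not isolated) | C=C(C)CC[C@H](Cc1c(OC)c(CC=C(C)C)c(OCOC)c(Br)c1OCOC)C(C)(O[Mg]Br)N(C)OC | intermediate
28 | (3R)-3-(Ar-methyl)-6-methylhept-6-en-2-one | C=C(C)CC[C@H](Cc1c(OC)c(CC=C(C)C)c(OCOC)c(Br)c1OCOC)C(C)=O | intermediate
29 | (3R)-3-(Ar-methyl)-2,6-dimethylhepta-1,6-diene | C=C(C)CC[C@H](Cc1c(OC)c(CC=C(C)C)c(OCOC)c(Br)c1OCOC)C(=C)C | intermediate
30 | 3-hydroxybenzaldehyde | O=Cc1cccc(O)c1 | starting material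
31 | 3-(tert-butyldimethylsilyloxy)benzaldehyde | O=Cc1cccc(O[Si](C)(C)C(C)(C)C)c1 | intermediate
32 | aryllithium from 29, Li in place of Br (not isolated) | C=C(C)CC[C@H](Cc1c(OC)c(CC=C(C)C)c(OCOC)c([Li])c1OCOC)C(=C)C | intermediate
33 | [3-(tert-butyldimethylsilyloxy)phenyl][4-methoxy-2,6-bis(methoxymethoxy)-3-(3-methylbut-2-en-1-yl)-5-R*-phenyl]methanol (carbinol epimers) | C=C(C)CC[C@H](Cc1c(OC)c(CC=C(C)C)c(OCOC)c(C(O)c2cccc(O[Si](C)(C)C(C)(C)C)c2)c1OCOC)C(=C)C | intermediate
34 | [3-(tert-butyldimethylsilyloxy)phenyl][4-methoxy-2,6-bis(methoxymethoxy)-3-(3-methylbut-2-en-1-yl)-5-R*-phenyl]methanone | C=C(C)CC[C@H](Cc1c(OC)c(CC=C(C)C)c(OCOC)c(C(=O)c2cccc(O[Si](C)(C)C(C)(C)C)c2)c1OCOC)C(=C)C | intermediate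
35 | (3-hydroxyphenyl)[4-methoxy-2,6-bis(methoxymethoxy)-3-(3-methylbut-2-en-1-yl)-5-R*-phenyl]methanone | C=C(C)CC[C@H](Cc1c(OC)c(CC=C(C)C)c(OCOC)c(C(=O)c2cccc(O)c2)c1OCOC)C(=C)C | intermediate
36 | (3-hydroxyphenyl){2,6-dihydroxy-4-methoxy-3-(3-methylbut-2-en-1-yl)-5-[(2R)-5-methyl-2-(prop-1-en-2-yl)hex-5-en-1-yl]phenyl}methanone | C=C(C)CC[C@H](Cc1c(O)c(C(=O)c2cccc(O)c2)c(O)c(CC=C(C)C)c1OC)C(=C)C | target

**Totals**
Total steps: 20. Longest linear sequence: 19 (steps 1–15 and 17–20, from compound 1); step 16 is a one-step side branch.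

**Three steps most likely to fail, each with a fallback**

Step 10 (Michael addition). Risk: the titanium Lewis acid may attack the aryl MOM ethers or polymerise the enone, and the bulky β-aryl group may slow the enolate. The fallback sets out from acid 15 and avoids Lewis acid altogether. The acid is converted with CDI and MeNH(OMe)·HCl into 3-Ar-N-methoxy-N-methylpropanamide F1. DIBAL-H at −78 °C reduces this to 3-Ar-propanal F2. An enamine-catalysed Michael addition of F2 to methyl vinyl ketone 19, with (R)-2-(methoxydiphenylmethyl)pyrrolidine (10 mol%) and ethyl 3,4-dihydroxybenzoate as co-catalyst at 4 °C, gives (2R)-2-(Ar-methyl)-5-oxohexanal F3; the diarylmethyl group blocks one enamine face. Pinnick oxidation (NaClO2, NaH2PO4, 2-methylbut-2-ene, t-BuOH/H2O) then gives keto acid 23, where the route resumes.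

Step 15 (second Wittig). Risk: the basic ylide enolises the α-branched methyl ketone, which returns starting material or erodes the (R) centre. The fallback sets out from ketone 28. Addition of Me3SiCH2Li/CeCl3 (THF, −78 °C), a non-basic organocerium, gives (3R)-3-(Ar-methyl)-2,6-dimethyl-1-(trimethylsilyl)hept-6-en-2-ol F4. Elimination with KH in THF (Peterson olefination) gives diene 29, where the route resumes.

Step 20 (final MOM removal). Risk: protic acid can make the freed ortho-phenols add to the prenyl or isopropenyl double bonds (chroman formation), or add methanol to the 1,1-disubstituted alkenes. The fallback sets out from ketone 34 and replaces steps 19 and 20. TMSOTf with 2,2′-bipyridyl in CH2Cl2 at 0 °C exchanges both aryl MOM ethers for trimethylsilyl ethers without free acid, giving [3-(tert-butyldimethylsilyloxy)phenyl][4-methoxy-3-(3-methylbut-2-en-1-yl)-5-R*-2,6-bis(trimethylsilyloxy)phenyl]methanone F5. TBAF in THF then removes all three silyl groups in one operation and gives target 36 directly.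

**Further compounds**
F1 | step 10 | 3-Ar-N-methoxy-N-methylpropanamide | CON(C)C(=O)CCc1c(OC)c(CC=C(C)C)c(OCOC)c(Br)c1OCOC
F2 | step 10 | 3-Ar-propanal | O=CCCc1c(OC)c(CC=C(C)C)c(OCOC)c(Br)c1OCOC
F3 | step 10 | (2R)-2-(Ar-methyl)-5-oxohexanal | CC(=O)CC[C@H](Cc1c(OC)c(CC=C(C)C)c(OCOC)c(Br)c1OCOC)C=O
F4 | step 15 | (3R)-3-(Ar-methyl)-2,6-dimethyl-1-(trimethylsilyl)hept-6-en-2-ol | C=C(C)CC[C@H](Cc1c(OC)c(CC=C(C)C)c(OCOC)c(Br)c1OCOC)C(C)(O)C[Si](C)(C)C
F5 | step 20 | [3-(tert-butyldimethylsilyloxy)phenyl][4-methoxy-3-(3-methylbut-2-en-1-yl)-5-R*-2,6-bis(trimethylsilyloxy)phenyl]methanone | C=C(C)CC[C@H](Cc1c(OC)c(CC=C(C)C)c(O[Si](C)(C)C)c(C(=O)c2cccc(O[Si](C)(C)C(C)(C)C)c2)c1O[Si](C)(C)C)C(=C)C
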